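**Retrosynthetic overview**
- Rings A and C are disconnected together. The flavanone goes back to an acyclic (S)-δ-hydroxy methoxy-enynone, C2(OH)–C3–C4(OMe)=C4a–C8a(=O)–C8≡C7–C6=C5–OMe. In the forward direction ring C closes first (O1–C8a) and ring A second (C4a–C5), in one flask. Ring B is bought.
- The enynone comes from acyl–oxygen opening of an (S)-6-aryl-4-methoxy-5,6-dihydropyran-2-one by lithiated (Z)-1-methoxybut-1-en-3-yne. This reagent supplies C5–C8: the alkyne is a masked C7 ketone and the enol ether a masked C5 aldehyde.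
- The lactone is a temporary ring that carries C2. It comes from 4-(geranyloxy)benzaldehyde and Brassard's diene by a catalytic asymmetric hetero-Diels–Alder reaction, which sets the only stereocentre.
- The aldehyde comes from 4-hydroxybenzaldehyde and geranyl bromide. The diene comes from methyl 3-methoxycrotonate.

Notation: flavanone numbering (O1, C2, C3, C4, C4a, C5–C8, C8a) is used for these atoms in every intermediate. "Geranyloxy" means [(2E)-3,7-dimethylocta-2,6-dien-1-yl]oxy.

Assumption: methyl (E)-3-methoxybut-2-enoate and (Z)-1-methoxybut-1-en-3-yne are catalogue items. The latter is sold in aqueous methanol and is extracted, dried and distilled before use.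

**Step 1**
Reactants: 1 4-hydroxybenzaldehyde; 2 geranyl bromide, (2E)-1-bromo-3,7-dimethylocta-2,6-diene
Product: 3 4-(geranyloxy)benzaldehyde
Conditions: K2CO3 (1.5 equiv), DMF, rt, 12 h
Reagents that add atoms: none
Why: Williamson ether synthesis in which the phenoxide displaces the primary allylic bromide by SN2, leaving the E alkene untouched and creating no stereocentre.

**Step 2**
Reactants: 4 methyl (E)-3-methoxybut-2-enoate
Product: 5 Brassard's diene, (1E)-1,3-dimethoxy-1-(trimethylsilyloxy)buta-1,3-diene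
Conditions: LiN(iPr)2 (1.1 equiv), THF, −78 °C; Me3SiCl (1.2 equiv), −78 °C to rt; distil
Reagents that add atoms: chlorotrimethylsilane, C[Si](C)(C)Cl
Why: Kinetic γ-deprotonation of the vinylogous carbonate followed by O-silylation (silyl ketene acetal formation) is the standard way to this 1,3-dioxygenated diene.

**Step 3**
Reactants: 3 4-(geranyloxy)benzaldehyde; 5 Brassard's diene
Product: 7 (6S)-6-[4-(geranyloxy)phenyl]-4-methoxy-5,6-dihydro-2H-pyran-2-one, via silyl aldol ester 6 (not isolated)
Conditions: Ti(OiPr)4 (20 mol %), (S)-BINOL (22 mol %), 4 Å MS, toluene, 0 °C to rt; then TFA (cat.), CH2Cl2, 0 °C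
Reagents that add atoms: none
Why: Catalytic asymmetric hetero-Diels–Alder reaction of Brassard's diene, run in its stepwise vinylogous Mukaiyama aldol–lactonisation mode, in which the (S)-BINOL complex of tetravalent titanium shields the Re face of the aldehyde so that the diene terminus adds to the Si face and sets C2 as S (O > aryl > CH2 > H), after which acid closes 6 to the lactone.

**Step 4**
Reactants: 7 (6S)-lactone; 8 (Z)-1-methoxybut-1-en-3-yne
Product: 10 (1S,3E,8Z)-1-[4-(geranyloxy)phenyl]-1-hydroxy-3,9-dimethoxynona-3,8-dien-6-yn-5-one, via lithium acetylide 9 (not isolated)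
Conditions: 8 (1.3 equiv), n-BuLi (1.25 equiv), THF, −78 °C, 30 min; add 7, −78 °C, 1 h; AcOH (1.5 equiv) in THF at −78 °C
Reagents that add atoms: none
Why: 1,2-Addition of a lithium acetylide to a lactone stops at the ketone because the lithium lactolate survives at −78 °C, and acyl–oxygen cleavage leaves the C2–O bond and its S configuration untouched, keeps C3 cis to the carbonyl (E enol ether) as reclosure requires, and brings in C5–C8.

**Step 5 (key step: rings C and A in one flask)**
Reactants: 10 acyclic (S)-hydroxy enynone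
Product: 13 (2S)-2-[4-(geranyloxy)phenyl]-7-hydroxy-2,3-dihydro-4H-chromen-4-one (target), via alkynyl lactol 11 (not isolated), via side-chain enone dihydropyranone 12 (not isolated)
Conditions: (+)-camphorsulfonic acid (10 mol %), dry CH2Cl2, 0 °C, 1 h; then THF–H2O (10:1) added to the same flask, rt to 40 °C
Reagents that add atoms: water, O
Why: Proposed new method: an acid-triggered sequence of lactolisation, Meyer–Schuster oxygen shift, Stork–Danheiser-type enol ether hydrolysis and polyketide-type aldol aromatisation, reasoned as follows: in the dry first phase the C2 hydroxyl is the only nucleophile and closes on the C8a ketone to lactol 11 (ring C), 11 ionises easily to an alkynyl oxocarbenium ion stabilised by O1 and the C4 methoxy group, the water just released returns at the distal alkyne carbon C7 and added water removes the C4 methyl enol ether to give 12, in which O1 blocks pyrone formation so that the nucleophilic vinylogous-ester carbon C4a can only attack the unmasked C5 aldehyde carbon, and loss of methanol with enolisation at C7 gives the phenol (ring A); the C2–O1 bond is never broken, so S is carried over; the closest known reaction types are the acid cyclisation of lactone-derived hydroxy methoxyenynones to spiroketal pyranones, the Meyer–Schuster rearrangement and the biomimetic aldol aromatisation of polyketide chains.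

**Compound list**
1 | 4-hydroxybenzaldehyde | O=Cc1ccc(O)cc1 | starting material
2 | geranyl bromide | CC(C)=CCC/C(C)=C/CBr | starting material
3 | 4-(geranyloxy)benzaldehyde | CC(C)=CCC/C(C)=C/COc1ccc(C=O)cc1 | intermediate
4 | methyl (E)-3-methoxybut-2-enoate | CO/C(C)=C/C(=O)OC | starting material
5 | (1E)-1,3-dimethoxy-1-(trimethylsilyloxy)buta-1,3-diene | C=C(OC)/C=C(\OC)O[Si](C)(C)C | intermediate
6 | methyl (2E,5S)-5-[4-(geranyloxy)phenyl]-3-methoxy-5-(trimethylsilyloxy)pent-2-enoate | CC(C)=CCC/C(C)=C/COc1ccc([C@@H](O[Si](C)(C)C)C/C(OC)=C\C(=O)OC)cc1 | intermediate (not isolated)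
7 | (6S)-6-[4-(geranyloxy)phenyl]-4-methoxy-5,6-dihydro-2H-pyran-2-one | CC(C)=CCC/C(C)=C/COc1ccc([C@@H]2CC(OC)=CC(=O)O2)cc1 | intermediate
8 | (Z)-1-methoxybut-1-en-3-yne | C#C/C=C\OC | starting material
9 | lithium (Z)-4-methoxybut-3-en-1-yn-1-ide | [Li]C#C/C=C\OC | intermediate (not isolated)
10 | (1S,3E,8Z)-1-[4-(geranyloxy)phenyl]-1-hydroxy-3,9-dimethoxynona-3,8-dien-6-yn-5-one | CC(C)=CCC/C(C)=C/COc1ccc([C@@H](O)C/C(OC)=C\C(=O)C#C/C=C\OC)cc1 | intermediate
11 | (6S)-6-[4-(geranyloxy)phenyl]-4-methoxy-2-[(3Z)-4-methoxybut-3-en-1-yn-1-yl]-5,6-dihydro-2H-pyran-2-ol, anomer mixture | CC(C)=CCC/C(C)=C/COc1ccc([C@@H]2CC(OC)=CC(O)(C#C/C=C\OC)O2)cc1 | intermediate (not isolated)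
12 | (2S)-2-[4-(geranyloxy)phenyl]-6-[(3Z)-4-methoxy-2-oxobut-3-en-1-yl]-2,3-dihydro-4H-pyran-4-one | CC(C)=CCC/C(C)=C/COc1ccc([C@@H]2CC(=O)C=C(CC(=O)/C=C\OC)O2)cc1 | intermediate (not isolated)
13 | (2S)-2-[4-(geranyloxy)phenyl]-7-hydroxy-2,3-dihydro-4H-chromen-4-one | CC(C)=CCC/C(C)=C/COc1ccc([C@@H]2CC(=O)c3ccc(O)cc3O2)cc1 | target

**Step count**
- Total steps: 5.
- Longest linear sequence: 4 (steps 1, 3, 4, 5).
- No protecting groups are used.

**Steps most likely to fail, with fallbacks**

Step 5 carries the most risk.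
- Water may hydrate the enynone before ring C closes. The free polyketide would then aromatise without O1 and drain into the racemic chalcone manifold.
- Compound 12 may be slow to close.
- The acid may ionise the 4-alkoxybenzylic C2–O bond.

The fallback sets out from 3 and builds the rings one at a time by two cycloadditions with commercial Danishefsky's diene.
- Ti(OiPr)4/(S)-BINOL gives the aldol (1E,5S)-5-[4-(geranyloxy)phenyl]-1-methoxy-5-(trimethylsilyloxy)pent-1-en-3-one F5.
- TFA closes it to (2S)-2-[4-(geranyloxy)phenyl]-2,3-dihydro-4H-pyran-4-one F6.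
- I2 and pyridine in CH2Cl2 give the α-iodo enone (2S)-2-[4-(geranyloxy)phenyl]-5-iodo-2,3-dihydro-4H-pyran-4-one F7.
- A second equivalent of the diene in toluene at 110 °C adds with its CH2 terminus at C8a to give the cycloadduct (2S)-2-[4-(geranyloxy)phenyl]-4a-iodo-5-methoxy-7-(trimethylsilyloxy)-2,3,4a,5,8,8a-hexahydro-4H-chromen-4-one F8.
- Et3N removes HI across C4a–C8a. A dilute citric acid work-up then removes methanol and the silyl group, which aromatises ring A. The sequence comes back to the route at 13.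

Step 4 is next.
- The vinylogous-carbonate carbonyl of 7 may be sluggish.
- The acetylide may act as a base at C3 and open the ring by E1cB to a dienoate.
- The acetylide may add twice.

The fallback sets out from 7 and changes the acyl donor.
- MeNH(OMe)·HCl with iPrMgCl in THF at −20 °C opens the lactone to the Weinreb amide (2E,5S)-5-[4-(geranyloxy)phenyl]-5-hydroxy-N,3-dimethoxy-N-methylpent-2-enamide F4.
- 2.2 equiv of 9 convert F4 through a chelated tetrahedral intermediate into the ketone only. The sequence comes back at 10.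

Step 3 is third. The electron-rich aldehyde is a slow partner, and the ee with this catalyst may be moderate.

The fallback sets out from 3 and uses a dioxinone as the acetoacetate unit.
- 2,2,6-Trimethyl-4H-1,3-dioxin-4-one with LiN(iPr)2 and Me3SiCl gives 2,2-dimethyl-6-methylene-4-(trimethylsilyloxy)-1,3-dioxine F1.
- A vinylogous Mukaiyama aldol with Cu(OTf)2, Bu4N[Ph3SiF2] and the Tol-BINAP antipode that gives the S carbinol delivers 6-{(2S)-2-[4-(geranyloxy)phenyl]-2-hydroxyethyl}-2,2-dimethyl-4H-1,3-dioxin-4-one F2.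
- Heating in toluene at 110 °C expels acetone, and the hydroxyl closes to (6S)-6-[4-(geranyloxy)phenyl]dihydro-2H-pyran-2,4(3H)-dione F3.
- O-methylation with Me2SO4 and K2CO3 in acetone comes back at 7.

**Further compounds**
F1 | step 3 | 2,2-dimethyl-6-methylene-4-(trimethylsilyloxy)-1,3-dioxine | C=C1C=C(O[Si](C)(C)C)OC(C)(C)O1
F2 | step 3 | 6-{(2S)-2-[4-(geranyloxy)phenyl]-2-hydroxyethyl}-2,2-dimethyl-4H-1,3-dioxin-4-one | CC(C)=CCC/C(C)=C/COc1ccc([C@@H](O)CC2=CC(=O)OC(C)(C)O2)cc1
F3 | step 3 | (6S)-6-[4-(geranyloxy)phenyl]dihydro-2H-pyran-2,4(3H)-dione | CC(C)=CCC/C(C)=C/COc1ccc([C@@H]2CC(=O)CC(=O)O2)cc1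
F4 | step 4 | (2E,5S)-5-[4-(geranyloxy)phenyl]-5-hydroxy-N,3-dimethoxy-N-methylpent-2-enamide | CC(C)=CCC/C(C)=C/COc1ccc([C@@H](O)C/C(OC)=C\C(=O)N(C)OC)cc1
F5 | step 5 | (1E,5S)-5-[4-(geranyloxy)phenyl]-1-methoxy-5-(trimethylsilyloxy)pent-1-en-3-one | CC(C)=CCC/C(C)=C/COc1ccc([C@@H](O[Si](C)(C)C)CC(=O)/C=C/OC)cc1
F6 | step 5 | (2S)-2-[4-(geranyloxy)phenyl]-2,3-dihydro-4H-pyran-4-one | CC(C)=CCC/C(C)=C/COc1ccc([C@@H]2CC(=O)C=CO2)cc1
F7 | step 5 | (2S)-2-[4-(geranyloxy)phenyl]-5-iodo-2,3-dihydro-4H-pyran-4-one | CC(C)=CCC/C(C)=C/COc1ccc([C@@H]2CC(=O)C(I)=CO2)cc1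
F8 | step 5 | (2S)-2-[4-(geranyloxy)phenyl]-4a-iodo-5-methoxy-7-(trimethylsilyloxy)-2,3,4a,5,8,8a-hexahydro-4H-chromen-4-one, new centres transient | CC(C)=CCC/C(C)=C/COc1ccc([C@@H]2CC(=O)C3(I)C(OC)C=C(O[Si](C)(C)C)CC3O2)cc1
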